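**Retrosynthetic overview**
- Target ⇐ fluoride cleavage of one silyl ester and one silyl ether from the fully assembled ester-aldehyde.
- C10 ester C–O bond and C12 aldehyde ⇐ one-pot acylative opening of a 10,12-oxolane by the (Z)-C16 acyl chloride, sulfoxide oxidation at C12, then C2 epimerisation.
- Oxolane C12–O bond ⇐ alkoxy-radical 1,5-hydrogen transfer from the 10S alcohol, which oxidises the unactivated C12 methyl.
- 10S alcohol ⇐ (−)-α-cedrene by C–H oxidation at C15 (SeO2, then NaClO2) and C10 (Rh2(cap)4/t-BuOOH, then NaBH4/CeCl3). The three carbocycles come intact from cedrene; the only ring formed is the temporary oxolane, opened again in the coupling.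
- Side chain ⇐ acetylide alkylation (oct-7-yn-1-ol + 8-bromooctanoic acid), then Lindlar semihydrogenation.

Assumption: the SMILES is read as (1S,2S,5S,7R,10S) in cedrane numbering, so the formyl group is trans to C10 across the cyclopentane, opposite to the C12 methyl of natural α-cedrene; C2 must therefore be inverted.
Numbering: cedrane (tricyclo[5.3.1.0(1,5)]undecane) with C1 spiro, C2 bearing C12, C6 bearing the geminal methyls, C8 bearing C15, and C11 the one-carbon bridge; C1, C5 and C7 stay as in α-cedrene throughout.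

**Step 1**
Reactants: 1 (−)-α-cedrene
Product: 2 cedr-8-en-15-al
Conditions: SeO2 (1.5 equiv), 1,4-dioxane, H2O (2 equiv), 90 °C
Reagents that add atoms: selenium dioxide, O=[Se]=O
Why: Riley allylic oxidation (ene reaction then [2,3]-sigmatropic shift) attacks the methyl on the more substituted alkene carbon, because the other allylic position there is the C7 bridgehead; no stereocentre is touched.

**Step 2**
Reactants: 2 cedr-8-en-15-al
Product: 3 cedr-8-en-15-oic acid
Conditions: NaClO2, NaH2PO4, 2-methylbut-2-ene, t-BuOH/H2O, 0 °C to rt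
Reagents that add atoms: sodium chlorite, [Na+].[O-]Cl=O
Why: Pinnick oxidation converts the enal to the acid without touching the trisubstituted alkene.

**Step 3**
Reactants: 3 cedr-8-en-15-oic acid
Product: 4 2-(trimethylsilyl)ethyl cedr-8-en-15-oate
Conditions: Me3SiCH2CH2OH, DCC, DMAP (cat.), CH2Cl2, 0 °C to rt
Reagents that add atoms: 2-(trimethylsilyl)ethanol, C[Si](C)(C)CCO
Why: Steglich esterification masks the acid as a fluoride-labile ester that survives the oxidising, reducing and Lewis-acidic steps that follow.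

**Step 4**
Reactants: 4 2-(trimethylsilyl)ethyl cedr-8-en-15-oate
Product: 5 2-(trimethylsilyl)ethyl 10-oxocedr-8-en-15-oate
Conditions: Rh2(cap)4 (1 mol %, cap = caprolactamate), t-BuOOH (70% aq., 6 equiv), K2CO3 (0.5 equiv), CH2Cl2, rt to 40 °C
Reagents that add atoms: tert-butyl hydroperoxide, CC(C)(C)OO
Why: Kharasch-type radical allylic C–H oxidation; the tert-butylperoxyl radical abstracts the only productive allylic hydrogen (C10–H2, γ to the ester) and the allyl radical is oxidised to the γ-keto enoate.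

**Step 5**
Reactants: 5 2-(trimethylsilyl)ethyl 10-oxocedr-8-en-15-oate
Product: 6 2-(trimethylsilyl)ethyl (10S)-10-hydroxycedr-8-en-15-oate
Conditions: NaBH4, CeCl3·7H2O, MeOH, −78 °C
Reagents that add atoms: none
Why: Luche 1,2-reduction; hydride should add from the face syn to the C11 bridge, since the other face is blocked by C5, C6 and the endo methyl on C6 (the same bias by which methyl nucleophiles give cedrol from the C8 ketone), placing the hydroxyl 10S and next to the C12 methyl.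

**Step 6**
Reactants: 6 2-(trimethylsilyl)ethyl (10S)-10-hydroxycedr-8-en-15-oate
Product: 9 2-(trimethylsilyl)ethyl (2R,10S)-10,12-epoxycedr-8-en-15-oate, via C10 hypoiodite 7 (not isolated), via 12-iodo alcohol 8 (not isolated)
Conditions: PhI(OAc)2 (1.6 equiv), I2 (1.0 equiv), cyclohexane/CH2Cl2, hν (tungsten lamp), 25–35 °C
Reagents that add atoms: none
Why: Suárez hypoiodite reaction; the C10 alkoxy radical lies within reach of the cis C12 methyl on the cyclopentane, so 1,5-hydrogen atom transfer, iodine capture and ring closure by the hydroxyl forge the C12–O bond, with C10 and C2 unchanged.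

**Step 7**
Reactants: 10 oct-7-yn-1-ol
Product: 11 tert-butyl(oct-7-yn-1-yloxy)diphenylsilane
Conditions: TBDPSCl, imidazole, CH2Cl2, rt
Reagents that add atoms: tert-butyl(chloro)diphenylsilane, CC(C)(C)[Si](Cl)(c1ccccc1)c1ccccc1
Why: standard silylation of the primary alcohol gives an ether stable to organolithiums, hydrogenation, acyl chloride formation and acyl triflates.

**Step 8**
Reactants: 11 tert-butyl(oct-7-yn-1-yloxy)diphenylsilane; 12 8-bromooctanoic acid
Product: 13 16-(tert-butyldiphenylsilyloxy)hexadec-9-ynoic acid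
Conditions: 11, n-BuLi, THF, −78 °C; lithium salt of 12 (12, n-BuLi, THF), HMPA, 0 °C to rt; 1 M HCl
Reagents that add atoms: none
Why: acetylide alkylation (SN2) of the primary bromide of the lithium carboxylate forms the C8–C9 bond and fixes the alkyne at C9–C10.

**Step 9**
Reactants: 13 16-(tert-butyldiphenylsilyloxy)hexadec-9-ynoic acid
Product: 14 (9Z)-16-(tert-butyldiphenylsilyloxy)hexadec-9-enoic acid
Conditions: H2 (1 atm), Pd/CaCO3 poisoned with Pb(OAc)2, quinoline, EtOAc, rt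
Reagents that add atoms: none
Why: Lindlar semihydrogenation adds H2 syn on the poisoned palladium surface and so sets the 9Z alkene.

**Step 10**
Reactants: 9 2-(trimethylsilyl)ethyl (2R,10S)-10,12-epoxycedr-8-en-15-oate; 14 (9Z)-16-(tert-butyldiphenylsilyloxy)hexadec-9-enoic acid
Product: 20 2-(trimethylsilyl)ethyl (2S,10S)-10-[(9Z)-16-(tert-butyldiphenylsilyloxy)hexadec-9-enoyloxy]-12-oxocedr-8-en-15-oate, via acid chloride 15 (not isolated), via acyl triflate 16 (not isolated), via 12-triflate ester 17 (not isolated), via alkoxysulfonium triflate 18 (not isolated), via cis-aldehyde 19 (not isolated)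
Conditions: 14, (COCl)2, DMF (cat.), CH2Cl2, 0 °C to rt, evaporate; then 9, AgOTf (1.4 equiv), 2,6-di-tert-butyl-4-methylpyridine (0.3 equiv), CH2Cl2, −40 to 0 °C; DMSO (5 equiv), −20 °C to rt; Et3N (4 equiv); DBU (0.3 equiv), rt
Reagents that add atoms: dimethyl sulfoxide, CS(C)=O
Why: Proposed new method: one-pot acylative ether scission with sulfoxide oxidation. Acyl triflate 16 O-acylates the oxolane oxygen of 9; triflate and then DMSO attack the primary C12 by SN2, while the C10–O bond and the 10S centre are kept because C10 is neopentylic and its allyl cation is destabilised by the enoate. Et3N collapses alkoxysulfonium 18 to cis-aldehyde 19, and DBU epimerises C2 to the trans (2S) aldehyde, which relieves the syn-pentane contact with the C10 acyloxy group. The closest known reactions are the acyl halide/Lewis acid cleavage of tetrahydrofurans to 4-halobutyl esters and the Kornblum oxidation of alkyl sulfonates.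

**Step 11**
Reactants: 20 2-(trimethylsilyl)ethyl (2S,10S)-10-[(9Z)-16-(tert-butyldiphenylsilyloxy)hexadec-9-enoyloxy]-12-oxocedr-8-en-15-oate
Product: 21 (2S,10S)-10-[(9Z)-16-hydroxyhexadec-9-enoyloxy]-12-oxocedr-8-en-15-oic acid (CNP0214056.2)
Conditions: n-Bu4NF (4 equiv), AcOH (2 equiv), THF, 0 °C to rt
Reagents that add atoms: none
Why: fluoride-induced desilylation frees the primary alcohol, and β-elimination of the 2-(trimethylsilyl)ethyl ester frees the acid; the buffered medium spares the C10 ester and the aldehyde, whose C2 centre is already at its thermodynamic configuration.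

**Compound list**
1 | (−)-α-cedrene, (1S,2R,5S,7S)-2,6,6,8-tetramethyltricyclo[5.3.1.0(1,5)]undec-8-ene | CC1(C)[C@H]2C[C@@]3(CC=C2C)[C@H](C)CC[C@@H]13 | starting material
2 | cedr-8-en-15-al (configuration of 1) | CC1(C)[C@H]2C[C@@]3(CC=C2C=O)[C@H](C)CC[C@@H]13 | intermediate
3 | cedr-8-en-15-oic acid (configuration of 1) | CC1(C)[C@H]2C[C@@]3(CC=C2C(=O)O)[C@H](C)CC[C@@H]13 | intermediate
4 | 2-(trimethylsilyl)ethyl cedr-8-en-15-oate | CC1(C)[C@H]2C[C@@]3(CC=C2C(=O)OCC[Si](C)(C)C)[C@H](C)CC[C@@H]13 | intermediate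
5 | 2-(trimethylsilyl)ethyl 10-oxocedr-8-en-15-oate | CC1(C)[C@H]2C[C@@]3(C(=O)C=C2C(=O)OCC[Si](C)(C)C)[C@H](C)CC[C@@H]13 | intermediate
6 | 2-(trimethylsilyl)ethyl (10S)-10-hydroxycedr-8-en-15-oate (hydroxyl anti to C11, cis to the C12 methyl) | CC1(C)[C@H]2C[C@@]3([C@@H](O)C=C2C(=O)OCC[Si](C)(C)C)[C@H](C)CC[C@@H]13 | intermediate
7 | C10 hypoiodite of 6 | CC1(C)[C@H]2C[C@@]3([C@@H](OI)C=C2C(=O)OCC[Si](C)(C)C)[C@H](C)CC[C@@H]13 | intermediate
8 | 2-(trimethylsilyl)ethyl (2R,10S)-10-hydroxy-12-iodocedr-8-en-15-oate | CC1(C)[C@H]2C[C@@]3([C@@H](O)C=C2C(=O)OCC[Si](C)(C)C)[C@H](CI)CC[C@@H]13 | intermediate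
9 | 2-(trimethylsilyl)ethyl (2R,10S)-10,12-epoxycedr-8-en-15-oate (oxolane O bridging C10 and C12) | CC1(C)[C@H]2C[C@@]3([C@@H](O4)C=C2C(=O)OCC[Si](C)(C)C)[C@H](C4)CC[C@@H]13 | intermediate
10 | oct-7-yn-1-ol | C#CCCCCCCO | starting material
11 | tert-butyl(oct-7-yn-1-yloxy)diphenylsilane | C#CCCCCCCO[Si](c1ccccc1)(c1ccccc1)C(C)(C)C | intermediate
12 | 8-bromooctanoic acid | OC(=O)CCCCCCCBr | starting material
13 | 16-(tert-butyldiphenylsilyloxy)hexadec-9-ynoic acid | OC(=O)CCCCCCCC#CCCCCCCO[Si](c1ccccc1)(c1ccccc1)C(C)(C)C | intermediate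
14 | (9Z)-16-(tert-butyldiphenylsilyloxy)hexadec-9-enoic acid | OC(=O)CCCCCCC/C=C\CCCCCCO[Si](c1ccccc1)(c1ccccc1)C(C)(C)C | intermediate
15 | (9Z)-16-(tert-butyldiphenylsilyloxy)hexadec-9-enoyl chloride | ClC(=O)CCCCCCC/C=C\CCCCCCO[Si](c1ccccc1)(c1ccccc1)C(C)(C)C | intermediate
16 | (9Z)-16-(tert-butyldiphenylsilyloxy)hexadec-9-enoyl trifluoromethanesulfonate | O=C(CCCCCCC/C=C\CCCCCCO[Si](c1ccccc1)(c1ccccc1)C(C)(C)C)OS(=O)(=O)C(F)(F)F | intermediate
17 | 2-(trimethylsilyl)ethyl (2R,10S)-10-[(9Z)-16-(tert-butyldiphenylsilyloxy)hexadec-9-enoyloxy]-12-(trifluoromethanesulfonyloxy)cedr-8-en-15-oate | CC1(C)[C@H]2C[C@@]3([C@@H](OC(=O)CCCCCCC/C=C\CCCCCCO[Si](c4ccccc4)(c4ccccc4)C(C)(C)C)C=C2C(=O)OCC[Si](C)(C)C)[C@H](COS(=O)(=O)C(F)(F)F)CC[C@@H]13 | intermediate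
18 | dimethyl(alkoxy)sulfonium triflate of 17 (C12–O–S+Me2) | CC1(C)[C@H]2C[C@@]3([C@@H](OC(=O)CCCCCCC/C=C\CCCCCCO[Si](c4ccccc4)(c4ccccc4)C(C)(C)C)C=C2C(=O)OCC[Si](C)(C)C)[C@H](CO[S+](C)C)CC[C@@H]13.[O-]S(=O)(=O)C(F)(F)F | intermediate
19 | 2-(trimethylsilyl)ethyl (2R,10S)-10-[(9Z)-16-(tert-butyldiphenylsilyloxy)hexadec-9-enoyloxy]-12-oxocedr-8-en-15-oate (formyl cis to C10) | CC1(C)[C@H]2C[C@@]3([C@@H](OC(=O)CCCCCCC/C=C\CCCCCCO[Si](c4ccccc4)(c4ccccc4)C(C)(C)C)C=C2C(=O)OCC[Si](C)(C)C)[C@H](C=O)CC[C@@H]13 | intermediate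
20 | 2-(trimethylsilyl)ethyl (2S,10S)-10-[(9Z)-16-(tert-butyldiphenylsilyloxy)hexadec-9-enoyloxy]-12-oxocedr-8-en-15-oate (formyl trans to C10) | CC1(C)[C@H]2C[C@@]3([C@@H](OC(=O)CCCCCCC/C=C\CCCCCCO[Si](c4ccccc4)(c4ccccc4)C(C)(C)C)C=C2C(=O)OCC[Si](C)(C)C)[C@@H](C=O)CC[C@@H]13 | intermediate
21 | (2S,10S)-10-[(9Z)-16-hydroxyhexadec-9-enoyloxy]-12-oxocedr-8-en-15-oic acid, (1S,2S,5S,7R,10S) | CC1(C)[C@H]2C[C@@]3([C@@H](OC(=O)CCCCCCC/C=C\CCCCCCO)C=C2C(=O)O)[C@@H](C=O)CC[C@@H]13 | target

**Step count and risks**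
Total steps: 11. Longest linear sequence: 8 (steps 1–6, 10, 11).

Step 6 (remote C–H etherification). The C10 alkoxy radical may fragment (C1–C10 β-scission) or the allylic carbinol may be oxidised back to ketone 5. The fallback avoids oxygen radicals and sets out from 6. Et2SiHCl/Et3N gives the diethylhydrosilyl ether F4. [Rh(cod)Cl]2/Xantphos with norbornene at 100 °C silylates the δ-methyl C–H to give the oxasilinane F5. H2O2/KHCO3 (Tamao–Fleming) gives the 10,12-diol F6. TsCl/pyridine gives the primary tosylate F7, which the C10 hydroxyl displaces on warming, and the route is rejoined at 9.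

Step 10 (proposed new one-pot coupling). The acyl triflate may react elsewhere (chain alkene, DMSO), and the C2 equilibrium may be less one-sided than expected. The fallback uses known chemistry and sets out from 9 and 15. NaI in MeCN converts 15 into the acyl iodide F8, which cleaves the oxolane at the primary carbon to give the 12-iodo ester F9. Kornblum oxidation (DMSO, NaHCO3, 90 °C) gives 19, and DBU equilibrates it to rejoin the route at 20; any remaining 19 is separated and re-equilibrated.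

Step 4 (γ-oxidation of the enoate). The C10 methylene is deactivated by the ester and flanked by a quaternary carbon, so conversion may be poor. The fallback reverses the order of the oxidations and sets out from 1. Rh2(cap)4/t-BuOOH on the electron-rich alkene gives cedr-8-en-10-one F1. SeO2 in dioxane oxidises the vinylogous C15 methyl to 10-oxocedr-8-en-15-al F2. Pinnick oxidation gives 10-oxocedr-8-en-15-oic acid F3, and Steglich esterification with 2-(trimethylsilyl)ethanol rejoins the route at 5.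

**Further compounds**
F1 | step 4 | cedr-8-en-10-one | CC1(C)[C@H]2C[C@@]3(C(=O)C=C2C)[C@H](C)CC[C@@H]13
F2 | step 4 | 10-oxocedr-8-en-15-al | CC1(C)[C@H]2C[C@@]3(C(=O)C=C2C=O)[C@H](C)CC[C@@H]13
F3 | step 4 | 10-oxocedr-8-en-15-oic acid | CC1(C)[C@H]2C[C@@]3(C(=O)C=C2C(=O)O)[C@H](C)CC[C@@H]13
F4 | step 6 | 2-(trimethylsilyl)ethyl (10S)-10-(diethylsilyloxy)cedr-8-en-15-oate | CC1(C)[C@H]2C[C@@]3([C@@H](O[SiH](CC)CC)C=C2C(=O)OCC[Si](C)(C)C)[C@H](C)CC[C@@H]13
F5 | step 6 | oxasilinane from F4 (diethylsilylene bridging O10 and C12) | CC1(C)[C@H]2C[C@@]3([C@@H](O[Si]4(CC)CC)C=C2C(=O)OCC[Si](C)(C)C)[C@H](C4)CC[C@@H]13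
F6 | step 6 | 2-(trimethylsilyl)ethyl (2R,10S)-10,12-dihydroxycedr-8-en-15-oate | CC1(C)[C@H]2C[C@@]3([C@@H](O)C=C2C(=O)OCC[Si](C)(C)C)[C@H](CO)CC[C@@H]13
F7 | step 6 | 2-(trimethylsilyl)ethyl (2R,10S)-10-hydroxy-12-(4-methylbenzenesulfonyloxy)cedr-8-en-15-oate | CC1(C)[C@H]2C[C@@]3([C@@H](O)C=C2C(=O)OCC[Si](C)(C)C)[C@H](COS(=O)(=O)c4ccc(C)cc4)CC[C@@H]13
F8 | step 10 | (9Z)-16-(tert-butyldiphenylsilyloxy)hexadec-9-enoyl iodide | IC(=O)CCCCCCC/C=C\CCCCCCO[Si](c1ccccc1)(c1ccccc1)C(C)(C)C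
F9 | step 10 | 2-(trimethylsilyl)ethyl (2R,10S)-10-[(9Z)-16-(tert-butyldiphenylsilyloxy)hexadec-9-enoyloxy]-12-iodocedr-8-en-15-oate | CC1(C)[C@H]2C[C@@]3([C@@H](OC(=O)CCCCCCC/C=C\CCCCCCO[Si](c4ccccc4)(c4ccccc4)C(C)(C)C)C=C2C(=O)OCC[Si](C)(C)C)[C@H](CI)CC[C@@H]13
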